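**Retrosynthetic overview**
- The heterocyclic ring is the only ring made and it is closed last, by intramolecular Friedel–Crafts acylation (C4–C4a) of an (S)-3-aryloxy-3-arylpropanoic acid. The symmetrical 3,5-dimethoxyphenoxy ring can give only the 5,7-dimethoxy pattern.
- The C2–O1 aryl ether comes from Mitsunobu inversion of an (R)-benzylic alcohol with 3,5-dimethoxyphenol. The future carboxyl carbon is carried as a TBS-protected primary alcohol so that no acidifying β-carbonyl is present during the etherification.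
- The (R)-carbinol comes from ketoreductase (KRED) reduction of achiral ethyl 3,4,5-trimethoxybenzoylacetate, followed by ester reduction to the 1,3-diol.
- Both benzene rings are bought preformed.

Assumption: the stereocentre in the SMILES is read as (2S), and the KRED is the (R)-selective (anti-Prelog) hit of a commercial ketoreductase screening panel.

**Route**

Step 1
Reactants: 1 ethyl 3-oxo-3-(3,4,5-trimethoxyphenyl)propanoate
Product: 2 ethyl (3R)-3-hydroxy-3-(3,4,5-trimethoxyphenyl)propanoate
Conditions: (R)-selective ketoreductase (KRED, NADPH-dependent alcohol dehydrogenase), NADP+ (cat.), iPrOH (15% v/v), KPi buffer pH 7.0, 30 °C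
Reagents that add atoms: none
Why: Ketoreductase-catalysed asymmetric carbonyl reduction, in which the enzyme delivers hydride from NADPH to one enantiotopic face of the aryl ketone (anti-Prelog sense) to set the (R)-carbinol in high ee while isopropanol recycles the cofactor.

Step 2
Reactants: 2 ethyl (3R)-3-hydroxy-3-(3,4,5-trimethoxyphenyl)propanoate
Product: 3 (1R)-1-(3,4,5-trimethoxyphenyl)propane-1,3-diol
Conditions: LiBH4, THF, 0 °C to rt; aq. NH4Cl
Reagents that add atoms: none
Why: Borohydride ester reduction (assisted by the β-hydroxyl) gives the primary alcohol and does not touch the carbinol stereocentre.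

Step 3
Reactants: 3 (1R)-1-(3,4,5-trimethoxyphenyl)propane-1,3-diol
Product: 4 (1R)-3-[(tert-butyldimethylsilyl)oxy]-1-(3,4,5-trimethoxyphenyl)propan-1-ol
Conditions: TBSCl (1.05 eq), imidazole, CH2Cl2, 0 °C
Reagents that add atoms: TBSCl, CC(C)(C)[Si](C)(C)Cl
Why: Silyl ether protection is strongly selective for the unhindered primary hydroxyl over the secondary benzylic one, leaving only the benzylic OH free.

Step 4
Reactants: 4 (1R)-3-[(tert-butyldimethylsilyl)oxy]-1-(3,4,5-trimethoxyphenyl)propan-1-ol; 5 3,5-dimethoxyphenol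
Product: 7 tert-butyl[(3S)-3-(3,5-dimethoxyphenoxy)-3-(3,4,5-trimethoxyphenyl)propoxy]dimethylsilane, via alkoxyphosphonium phenoxide 6 (not isolated)
Conditions: PPh3, DIAD, toluene, 0 °C to rt
Reagents that add atoms: none
Why: Mitsunobu etherification, in which the phenoxide displaces the oxyphosphonium group by SN2 with inversion and so converts the (R)-carbinol into the (S)-aryl ether, with no β-carbonyl present to promote elimination.

Step 5
Reactants: 7 tert-butyl[(3S)-3-(3,5-dimethoxyphenoxy)-3-(3,4,5-trimethoxyphenyl)propoxy]dimethylsilane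
Product: 8 (3S)-3-(3,5-dimethoxyphenoxy)-3-(3,4,5-trimethoxyphenyl)propan-1-ol
Conditions: TBAF, THF, 0 °C to rt
Reagents that add atoms: none
Why: Fluoride-mediated desilylation frees the primary alcohol without affecting the aryl ether or the stereocentre.

Step 6
Reactants: 8 (3S)-3-(3,5-dimethoxyphenoxy)-3-(3,4,5-trimethoxyphenyl)propan-1-ol
Product: 10 (3S)-3-(3,5-dimethoxyphenoxy)-3-(3,4,5-trimethoxyphenyl)propanoic acid, via aldehyde 9 (not isolated)
Conditions: TEMPO (0.2 eq), PhI(OAc)2 (2.5 eq), MeCN/H2O 1:1, rt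
Reagents that add atoms: water, O
Why: TEMPO/BAIB oxoammonium oxidation takes the primary alcohol through the aldehyde hydrate to the acid under near-neutral, chlorine-free conditions that spare the electron-rich rings and the β-aryloxy stereocentre.

Step 7
Reactants: 10 (3S)-3-(3,5-dimethoxyphenoxy)-3-(3,4,5-trimethoxyphenyl)propanoic acid
Product: 12 (2S)-5,7-dimethoxy-2-(3,4,5-trimethoxyphenyl)chroman-4-one, via mixed trifluoroacetic anhydride 11 (not isolated)
Conditions: TFAA (2 eq), CH2Cl2, 0 °C; cold aq. NaHCO3 quench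
Reagents that add atoms: none
Why: Intramolecular Friedel–Crafts acylation via the mixed anhydride occurs ortho to the ether oxygen of the highly nucleophilic phloroglucinol-type ring (both ortho positions are equivalent, and six-ring closure beats indanone formation on the less nucleophilic trimethoxyphenyl ring), closing the chromanone without touching C2.

**Compound list**

1 | ethyl 3-oxo-3-(3,4,5-trimethoxyphenyl)propanoate | CCOC(=O)CC(=O)c1cc(OC)c(OC)c(OC)c1 | starting material
2 | ethyl (3R)-3-hydroxy-3-(3,4,5-trimethoxyphenyl)propanoate | CCOC(=O)C[C@@H](O)c1cc(OC)c(OC)c(OC)c1 | intermediate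
3 | (1R)-1-(3,4,5-trimethoxyphenyl)propane-1,3-diol | OCC[C@@H](O)c1cc(OC)c(OC)c(OC)c1 | intermediate
4 | (1R)-3-[(tert-butyldimethylsilyl)oxy]-1-(3,4,5-trimethoxyphenyl)propan-1-ol | CC(C)(C)[Si](C)(C)OCC[C@@H](O)c1cc(OC)c(OC)c(OC)c1 | intermediate
5 | 3,5-dimethoxyphenol | COc1cc(O)cc(OC)c1 | starting material
6 | [(1R)-3-[(tert-butyldimethylsilyl)oxy]-1-(3,4,5-trimethoxyphenyl)propoxy]triphenylphosphonium 3,5-dimethoxyphenoxide | CC(C)(C)[Si](C)(C)OCC[C@@H](O[P+](c1ccccc1)(c1ccccc1)c1ccccc1)c1cc(OC)c(OC)c(OC)c1.[O-]c1cc(OC)cc(OC)c1 | intermediate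
7 | tert-butyl[(3S)-3-(3,5-dimethoxyphenoxy)-3-(3,4,5-trimethoxyphenyl)propoxy]dimethylsilane | CC(C)(C)[Si](C)(C)OCC[C@H](Oc1cc(OC)cc(OC)c1)c1cc(OC)c(OC)c(OC)c1 | intermediate
8 | (3S)-3-(3,5-dimethoxyphenoxy)-3-(3,4,5-trimethoxyphenyl)propan-1-ol | OCC[C@H](Oc1cc(OC)cc(OC)c1)c1cc(OC)c(OC)c(OC)c1 | intermediate
9 | (3S)-3-(3,5-dimethoxyphenoxy)-3-(3,4,5-trimethoxyphenyl)propanal | O=CC[C@H](Oc1cc(OC)cc(OC)c1)c1cc(OC)c(OC)c(OC)c1 | intermediate
10 | (3S)-3-(3,5-dimethoxyphenoxy)-3-(3,4,5-trimethoxyphenyl)propanoic acid | OC(=O)C[C@H](Oc1cc(OC)cc(OC)c1)c1cc(OC)c(OC)c(OC)c1 | intermediate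
11 | (3S)-3-(3,5-dimethoxyphenoxy)-3-(3,4,5-trimethoxyphenyl)propanoic trifluoroacetic anhydride | O=C(C[C@H](Oc1cc(OC)cc(OC)c1)c1cc(OC)c(OC)c(OC)c1)OC(=O)C(F)(F)F | intermediate
12 | (2S)-5,7-dimethoxy-2-(3,4,5-trimethoxyphenyl)chroman-4-one | COc1cc(OC)c2c(c1)O[C@H](c1cc(OC)c(OC)c(OC)c1)CC2=O | target

**Totals**
Total step count: 7. Longest linear sequence: 7 steps (1 to 12).

**Steps most likely to fail**

Step 4 (Mitsunobu etherification). The risks are partial racemisation through a benzylic cation, elimination to the styrene and C-alkylation of the phenol. The fallback sets out from compound 1 and comes back at compound 7. Compound 1 is reduced with the enantiocomplementary Prelog-selective ketoreductase to ethyl (3S)-3-hydroxy-3-(3,4,5-trimethoxyphenyl)propanoate F1. LiBH4 reduction gives (1S)-1-(3,4,5-trimethoxyphenyl)propane-1,3-diol F2, and selective silylation gives (1S)-3-[(tert-butyldimethylsilyl)oxy]-1-(3,4,5-trimethoxyphenyl)propan-1-ol F3. The aryl ether is then made by copper-catalysed Ullmann-type O-arylation of F3 with 1-iodo-3,5-dimethoxybenzene (CuI, 3,4,7,8-tetramethyl-1,10-phenanthroline, Cs2CO3, toluene, 100 °C). The new C–O bond forms at the arene and the carbinol C–O bond is never broken, so configuration is retained and the (S)-alcohol gives 7 directly.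

Step 6 (oxidation to the acid). The risk is attack of the oxidant on the very electron-rich aryl ether ring, or loss of phenoxide from the β-aryloxy aldehyde. The fallback sets out from compound 2 and comes back at compound 10. Compound 2 is etherified directly with 5 under Mitsunobu conditions (PPh3, DIAD, toluene, −10 °C) to ethyl (3S)-3-(3,5-dimethoxyphenoxy)-3-(3,4,5-trimethoxyphenyl)propanoate F4, accepting some cinnamate from elimination. The ester is then cleaved with a hydrolase (pig liver esterase, pH 7.5 phosphate buffer with 10% acetone, 30 °C; Me3SnOH in DCE at 70 °C if the enzyme is slow) to give 10. The carboxyl carbon stays at the acid oxidation level throughout, so no oxidant meets the electron-rich rings, and the neutral hydrolysis avoids E1cB loss of the phenoxide.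

Step 7 (Friedel–Crafts ring closure). The risk is acid-induced ionisation of the benzylic aryl ether, giving racemisation or cleavage, or competing indanone formation. The fallback sets out from compounds 4 and 5 and comes back at compound 12. Compound 5 is brominated (NBS, CH2Cl2, −78 °C, separation from the 4-bromo isomer) to 2-bromo-3,5-dimethoxyphenol F5. Mitsunobu reaction of 4 with F5 gives tert-butyl[(3S)-3-(2-bromo-3,5-dimethoxyphenoxy)-3-(3,4,5-trimethoxyphenyl)propoxy]dimethylsilane F6. TBAF gives (3S)-3-(2-bromo-3,5-dimethoxyphenoxy)-3-(3,4,5-trimethoxyphenyl)propan-1-ol F7, and TEMPO/BAIB oxidation gives (3S)-3-(2-bromo-3,5-dimethoxyphenoxy)-3-(3,4,5-trimethoxyphenyl)propanoic acid F8. Parham cyclisation (n-BuLi 2.2 eq, THF, −100 to −78 °C) then performs bromine–lithium exchange on the lithium carboxylate, and the aryllithium attacks the carboxylate to give 12 after aqueous quench. This is an anionic, acid-free ring closure whose regiochemistry is fixed by the bromine.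

**Further compounds**

F1 | step 4 | ethyl (3S)-3-hydroxy-3-(3,4,5-trimethoxyphenyl)propanoate | CCOC(=O)C[C@H](O)c1cc(OC)c(OC)c(OC)c1
F2 | step 4 | (1S)-1-(3,4,5-trimethoxyphenyl)propane-1,3-diol | OCC[C@H](O)c1cc(OC)c(OC)c(OC)c1
F3 | step 4 | (1S)-3-[(tert-butyldimethylsilyl)oxy]-1-(3,4,5-trimethoxyphenyl)propan-1-ol | CC(C)(C)[Si](C)(C)OCC[C@H](O)c1cc(OC)c(OC)c(OC)c1
F4 | step 6 | ethyl (3S)-3-(3,5-dimethoxyphenoxy)-3-(3,4,5-trimethoxyphenyl)propanoate | CCOC(=O)C[C@H](Oc1cc(OC)cc(OC)c1)c1cc(OC)c(OC)c(OC)c1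
F5 | step 7 | 2-bromo-3,5-dimethoxyphenol | COc1cc(O)c(Br)c(OC)c1
F6 | step 7 | tert-butyl[(3S)-3-(2-bromo-3,5-dimethoxyphenoxy)-3-(3,4,5-trimethoxyphenyl)propoxy]dimethylsilane | CC(C)(C)[Si](C)(C)OCC[C@H](Oc1cc(OC)cc(OC)c1Br)c1cc(OC)c(OC)c(OC)c1
F7 | step 7 | (3S)-3-(2-bromo-3,5-dimethoxyphenoxy)-3-(3,4,5-trimethoxyphenyl)propan-1-ol | OCC[C@H](Oc1cc(OC)cc(OC)c1Br)c1cc(OC)c(OC)c(OC)c1
F8 | step 7 | (3S)-3-(2-bromo-3,5-dimethoxyphenoxy)-3-(3,4,5-trimethoxyphenyl)propanoic acid | OC(=O)C[C@H](Oc1cc(OC)cc(OC)c1Br)c1cc(OC)c(OC)c(OC)c1
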